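**Plan**

- Retrosynthesis: the benzyl groups and the 5-O-methyl group are removed last, the C3–O bond is cut next, and ring C is then opened at C4a–C4, C4–C3 and O1–C2.
- Enabling feature: C4 is an isolated carbonyl carbon between C4a of ring A and C3, and O1 sits on C8a next to C4a. Carbon monoxide can therefore supply C4, an ortho-iodophenol supplies O1, C8a and C4a, and an arylalkyne supplies C2, C3 and ring B.
- Forward: the ring A iodophenol is made from 2-hydroxy-4,6-dimethoxybenzaldehyde, with one diethylcarbamate serving first as protecting group and then as ortho-directing group. The ring B alkyne is made from 3,5-dihydroxy-4-methoxybenzoic acid.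
- Ring C is closed in the three-component carbonylative coupling. C3 hydroxylation and one Lewis-acid deprotection (two benzyl ethers and the 5-O-methyl) finish the route.
- Stereochemistry: the target has no stereocentre, so none has to be set.

Key step: step 10

Assumption: flavone numbering is used throughout (O1, C2, C3, C4, C4a, C5 to C8, C8a; primed numbers for ring B). The benzo ring is ring A, the pyranone is ring C and the 2-aryl group is ring B.

**Route**

Step 1
Reactants: 1 2-hydroxy-4,6-dimethoxybenzaldehyde; 2 N,N-diethylcarbamoyl chloride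
Product: 3 2-formyl-3,5-dimethoxyphenyl N,N-diethylcarbamate
Conditions: K2CO3, MeCN, reflux
Reagents that add atoms: none
Why: O-carbamoylation of the phenoxide (acyl substitution at the carbamoyl chloride) should be clean, and the carbamate formed is inert to the peracid, mild base and alkylation that follow and later directs the lithiation.

Step 2
Reactants: 3 2-formyl-3,5-dimethoxyphenyl N,N-diethylcarbamate
Product: 5 2-hydroxy-3,5-dimethoxyphenyl N,N-diethylcarbamate, via aryl formate 4 (not isolated)
Conditions: mCPBA (1.1 equiv), CH2Cl2, 0 °C to rt; then Et3N, MeOH, rt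
Reagents that add atoms: meta-chloroperbenzoic acid, OOC(=O)c1cccc(Cl)c1
Why: In this Baeyer–Villiger (Dakin-type) oxidation the aryl group, which carries ortho and para oxygen donors, should migrate in preference to hydride to give formate 4, and mild methanolysis should cleave the formate while the much less electrophilic diethylcarbamate stays in place.

Step 3
Reactants: 5 2-hydroxy-3,5-dimethoxyphenyl N,N-diethylcarbamate
Product: 6 2,3,5-trimethoxyphenyl N,N-diethylcarbamate
Conditions: MeI, K2CO3, DMF, rt to 40 °C
Reagents that add atoms: iodomethane, CI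
Why: Williamson O-methylation of the only free phenol should be straightforward, and the tertiary carbamate is not expected to migrate or cleave under carbonate base.

Step 4
Reactants: 6 2,3,5-trimethoxyphenyl N,N-diethylcarbamate
Product: 8 2-iodo-3,5,6-trimethoxyphenyl N,N-diethylcarbamate, via aryllithium 7 (not isolated)
Conditions: s-BuLi, TMEDA, THF, −78 °C; then I2, THF, −78 °C to rt
Reagents that add atoms: iodine, II
Why: In this directed ortho-metalation the O-carbamate is the strongest directing group and its only free ortho position also lies ortho to a methoxy group, so deprotonation should occur there and not between the two methoxy groups, and iodine should trap aryllithium 7 at −78 °C before an anionic ortho-Fries shift can begin.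

Step 5
Reactants: 8 2-iodo-3,5,6-trimethoxyphenyl N,N-diethylcarbamate
Product: 9 2-iodo-3,5,6-trimethoxyphenol
Conditions: NaOH, EtOH/H2O, reflux; then aq. HCl
Reagents that add atoms: none
Why: Base hydrolysis of the aryl carbamate (acyl substitution by hydroxide at the carbamate carbonyl) should free the phenol, since the aryl iodide and the methyl ethers are inert to ethanolic NaOH.

Step 6
Reactants: 10 3,5-dihydroxy-4-methoxybenzoic acid
Product: 11 benzyl 3,5-bis(benzyloxy)-4-methoxybenzoate
Conditions: BnBr (3.3 equiv), K2CO3, DMF, 60 °C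
Reagents that add atoms: benzyl bromide, BrCc1ccccc1
Why: Williamson alkylation of both phenoxides and of the carboxylate in one operation should give the tribenzyl compound, with the 4-methoxy group untouched.

Step 7
Reactants: 11 benzyl 3,5-bis(benzyloxy)-4-methoxybenzoate
Product: 12 [3,5-bis(benzyloxy)-4-methoxyphenyl]methanol
Conditions: LiAlH4, THF, 0 °C to rt
Reagents that add atoms: none
Why: Hydride reduction of the ester to the primary alcohol is reliable and leaves aryl benzyl ethers intact.

Step 8
Reactants: 12 [3,5-bis(benzyloxy)-4-methoxyphenyl]methanol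
Product: 13 3,5-bis(benzyloxy)-4-methoxybenzaldehyde
Conditions: MnO2, CH2Cl2, rt
Reagents that add atoms: none
Why: MnO2 oxidation is selective for benzylic alcohols and should stop at the aldehyde.

Step 9
Reactants: 13 3,5-bis(benzyloxy)-4-methoxybenzaldehyde
Product: 14 1,3-bis(benzyloxy)-5-ethynyl-2-methoxybenzene
Conditions: dimethyl (1-diazo-2-oxopropyl)phosphonate, K2CO3, MeOH/THF, rt
Reagents that add atoms: dimethyl (1-diazo-2-oxopropyl)phosphonate, CC(=O)C(=[N+]=[N-])P(=O)(OC)OC
Why: Ohira–Bestmann (Seyferth–Gilbert) homologation should convert the non-enolisable aryl aldehyde into the terminal alkyne under mild carbonate conditions that leave the benzyl ethers alone.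

Step 10
Reactants: 9 2-iodo-3,5,6-trimethoxyphenol; 14 1,3-bis(benzyloxy)-5-ethynyl-2-methoxybenzene; 15 carbon monoxide
Product: 18 2-[3,5-bis(benzyloxy)-4-methoxyphenyl]-5,7,8-trimethoxy-4H-chromen-4-one, via ynone 16 (not isolated), via enaminone 17 (not isolated)
Conditions: PdCl2(PPh3)2 (5 mol %), CO (20 bar), Et2NH, 120 °C, autoclave
Reagents that add atoms: none
Why: Zerovalent palladium generated from divalent PdCl2(PPh3)2 should insert into the C4a–I bond of 9, CO should insert to give an aroylpalladium species, and the alkyne 14, deprotonated by diethylamine on palladium, should be transferred and reductively eliminated to give ynone 16, which forms C4a–C4 and C4–C3. Diethylamine should then add to C2 of 16 to give enaminone 17, and the C8a hydroxyl should close ring C by 6-endo-trig addition–elimination at C2 (the O1–C2 bond), releasing diethylamine. The closest known reaction type is the palladium-catalysed carbonylative Sonogashira annulation of 2-iodophenols with terminal arylalkynes to flavones in a secondary amine. No stereocentre is formed. Carbonylation has to outrun direct alkynylation (leading to a benzofuran) and aminocarbonylation (a salicylamide), and 6-endo closure has to outrun 5-exo closure (an aurone); the copper-free system under CO pressure and the ready CO insertion of the electron-rich arylpalladium favour the ynone, and the enaminone carries its leaving group on C2 so that only the six-membered ring can form. The 5,7,8-trimethoxy pattern cannot scramble because the hydroxyl of 9 is fixed between the iodine-bearing carbon and the methoxy-bearing carbon that becomes C8.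

Step 11
Reactants: 18 2-[3,5-bis(benzyloxy)-4-methoxyphenyl]-5,7,8-trimethoxy-4H-chromen-4-one
Product: 21 2-[3,5-bis(benzyloxy)-4-methoxyphenyl]-3-hydroxy-5,7,8-trimethoxy-4H-chromen-4-one, via 3-lithioflavone 19 (not isolated), via dimethyl boronate 20 (not isolated)
Conditions: LiN(i-Pr)2 (LDA), THF, −78 °C; B(OMe)3, −78 °C to rt; then AcOH, 30% H2O2, rt
Reagents that add atoms: hydrogen peroxide, OO
Why: C3 of a flavone is the most acidic C–H (vinylic, next to the carbonyl), so kinetic lithiation at −78 °C, borate trapping and peroxide oxidation of the C–B bond (lithiation–borylation–oxidation) should install the 3-hydroxyl without touching the benzyl or methyl ethers.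

Step 12
Reactants: 21 2-[3,5-bis(benzyloxy)-4-methoxyphenyl]-3-hydroxy-5,7,8-trimethoxy-4H-chromen-4-one
Product: 22 2-(3,5-dihydroxy-4-methoxyphenyl)-3,5-dihydroxy-7,8-dimethoxy-4H-chromen-4-one (target)
Conditions: BCl3 (excess), pentamethylbenzene, CH2Cl2, −78 °C to 0 °C; then aq. HCl
Reagents that add atoms: none
Why: In this Lewis-acid ether cleavage, BCl3 with pentamethylbenzene as benzyl-cation trap should remove both aryl benzyl ethers at low temperature, and on warming boron chelated between the C4 carbonyl and the peri 5-methoxy oxygen should deliver chloride to that methyl group only, leaving the non-chelated 7-, 8- and 4'-methoxy groups.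

**Compound list**

1 | 2-hydroxy-4,6-dimethoxybenzaldehyde | COc1cc(O)c(C=O)c(OC)c1 | starting material
2 | N,N-diethylcarbamoyl chloride | CCN(CC)C(=O)Cl | starting material
3 | 2-formyl-3,5-dimethoxyphenyl N,N-diethylcarbamate | CCN(CC)C(=O)Oc1cc(OC)cc(OC)c1C=O | intermediate
4 | 2-[(diethylcarbamoyl)oxy]-4,6-dimethoxyphenyl formate | CCN(CC)C(=O)Oc1cc(OC)cc(OC)c1OC=O | intermediate (not isolated)
5 | 2-hydroxy-3,5-dimethoxyphenyl N,N-diethylcarbamate | CCN(CC)C(=O)Oc1cc(OC)cc(OC)c1O | intermediate
6 | 2,3,5-trimethoxyphenyl N,N-diethylcarbamate | CCN(CC)C(=O)Oc1cc(OC)cc(OC)c1OC | intermediate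
7 | 2-lithio-3,5,6-trimethoxyphenyl N,N-diethylcarbamate | CCN(CC)C(=O)Oc1c([Li])c(OC)cc(OC)c1OC | intermediate (not isolated)
8 | 2-iodo-3,5,6-trimethoxyphenyl N,N-diethylcarbamate | CCN(CC)C(=O)Oc1c(I)c(OC)cc(OC)c1OC | intermediate
9 | 2-iodo-3,5,6-trimethoxyphenol | Oc1c(I)c(OC)cc(OC)c1OC | intermediate
10 | 3,5-dihydroxy-4-methoxybenzoic acid | COc1c(O)cc(C(=O)O)cc1O | starting material
11 | benzyl 3,5-bis(benzyloxy)-4-methoxybenzoate | COc1c(OCc2ccccc2)cc(C(=O)OCc2ccccc2)cc1OCc1ccccc1 | intermediate
12 | [3,5-bis(benzyloxy)-4-methoxyphenyl]methanol | COc1c(OCc2ccccc2)cc(CO)cc1OCc1ccccc1 | intermediate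
13 | 3,5-bis(benzyloxy)-4-methoxybenzaldehyde | COc1c(OCc2ccccc2)cc(C=O)cc1OCc1ccccc1 | intermediate
14 | 1,3-bis(benzyloxy)-5-ethynyl-2-methoxybenzene | C#Cc1cc(OCc2ccccc2)c(OC)c(OCc2ccccc2)c1 | intermediate
15 | carbon monoxide | [C-]#[O+] | starting material
16 | 3-[3,5-bis(benzyloxy)-4-methoxyphenyl]-1-(2-hydroxy-3,4,6-trimethoxyphenyl)prop-2-yn-1-one | COc1cc(OC)c(C(=O)C#Cc2cc(OCc3ccccc3)c(OC)c(OCc3ccccc3)c2)c(O)c1OC | intermediate (not isolated)
17 | (E)-3-[3,5-bis(benzyloxy)-4-methoxyphenyl]-3-(diethylamino)-1-(2-hydroxy-3,4,6-trimethoxyphenyl)prop-2-en-1-one | COc1cc(OC)c(C(=O)/C=C(/N(CC)CC)c2cc(OCc3ccccc3)c(OC)c(OCc3ccccc3)c2)c(O)c1OC | intermediate (not isolated)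
18 | 2-[3,5-bis(benzyloxy)-4-methoxyphenyl]-5,7,8-trimethoxy-4H-chromen-4-one | COc1cc(OC)c2c(=O)cc(-c3cc(OCc4ccccc4)c(OC)c(OCc4ccccc4)c3)oc2c1OC | intermediate
19 | 2-[3,5-bis(benzyloxy)-4-methoxyphenyl]-3-lithio-5,7,8-trimethoxy-4H-chromen-4-one | COc1cc(OC)c2c(=O)c([Li])c(-c3cc(OCc4ccccc4)c(OC)c(OCc4ccccc4)c3)oc2c1OC | intermediate (not isolated)
20 | dimethyl {2-[3,5-bis(benzyloxy)-4-methoxyphenyl]-5,7,8-trimethoxy-4-oxo-4H-chromen-3-yl}boronate | COB(OC)c1c(-c2cc(OCc3ccccc3)c(OC)c(OCc3ccccc3)c2)oc2c(OC)c(OC)cc(OC)c2c1=O | intermediate (not isolated)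
21 | 2-[3,5-bis(benzyloxy)-4-methoxyphenyl]-3-hydroxy-5,7,8-trimethoxy-4H-chromen-4-one | COc1cc(OC)c2c(=O)c(O)c(-c3cc(OCc4ccccc4)c(OC)c(OCc4ccccc4)c3)oc2c1OC | intermediate
22 | 2-(3,5-dihydroxy-4-methoxyphenyl)-3,5-dihydroxy-7,8-dimethoxy-4H-chromen-4-one | COc1cc(O)c2c(=O)c(O)c(-c3cc(O)c(OC)c(O)c3)oc2c1OC | target

**Step count**

Total step count: 12.
Longest linear sequence: 8 steps (steps 1 to 5, then 10 to 12). The ring B branch (steps 6 to 9) joins at step 10.

**Steps most likely to fail**

Step 10. Oxidative addition into the electron-rich, doubly ortho-substituted C–I bond may be slow, so that direct alkynylation followed by furan closure, or capture of the aroylpalladium species by diethylamine, could overtake ynone formation. The fallback builds the same ynone without palladium or CO, setting out from 9 and 14 and returning to the route at 18.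
- Phenol 9 would be protected with MOMCl and i-Pr2NEt as 2-iodo-1,4,5-trimethoxy-3-(methoxymethoxy)benzene F1.
- Alkyne 14 would be deprotonated with n-BuLi to the lithium acetylide {[3,5-bis(benzyloxy)-4-methoxyphenyl]ethynyl}lithium F2, which N-methoxy-N-methylcarbamoyl chloride should acylate to 3-[3,5-bis(benzyloxy)-4-methoxyphenyl]-N-methoxy-N-methylprop-2-ynamide F3.
- Iodine–lithium exchange on F1 with n-BuLi at −78 °C should give [3,4,6-trimethoxy-2-(methoxymethoxy)phenyl]lithium F4, whose addition to the Weinreb amide F3 should stop at the ketone 3-[3,5-bis(benzyloxy)-4-methoxyphenyl]-1-[3,4,6-trimethoxy-2-(methoxymethoxy)phenyl]prop-2-yn-1-one F5.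
- HCl in MeOH should remove the methoxymethyl group to give ynone 16, here isolated, and diethylamine in EtOH should close ring C through enaminone 17 to flavone 18.

Step 11. The C3-lithiated chromone may open by beta-elimination of the ring A phenoxide (O1–C2 cleavage), or lithiation may be incomplete, before the borate is formed. The fallback sets out from 18 and returns at 21. Dimethyldioxirane in acetone/CH2Cl2 at 0 °C should epoxidise the C2–C3 double bond to racemic, cis-fused 2-[3,5-bis(benzyloxy)-4-methoxyphenyl]-2,3-epoxy-5,7,8-trimethoxy-2,3-dihydro-4H-chromen-4-one F6. Catalytic p-TsOH in CH2Cl2 should then open the oxirane at C2 and tautomerise it to the 3-hydroxyflavone 21.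

Step 12. The Lewis acid may remove a second methyl group (the 4'-O-methyl flanked by two boron-bound oxygens), or benzyl cations may alkylate ring A, during the combined debenzylation and demethylation. The fallback separates the two events, setting out from 21 and returning at 22. Hydrogenolysis (H2, palladium metal on carbon, Pd/C, EtOAc/MeOH, rt) should give 2-(3,5-dihydroxy-4-methoxyphenyl)-3-hydroxy-5,7,8-trimethoxy-4H-chromen-4-one F7 without any cationic intermediate. AlCl3 in MeCN, which acts through the C4 carbonyl chelate, should then cleave only the 5-O-methyl group to give 22.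

**Further compounds**

F1 | step 10 | 2-iodo-1,4,5-trimethoxy-3-(methoxymethoxy)benzene | COCOc1c(I)c(OC)cc(OC)c1OC
F2 | step 10 | {[3,5-bis(benzyloxy)-4-methoxyphenyl]ethynyl}lithium | [Li]C#Cc1cc(OCc2ccccc2)c(OC)c(OCc2ccccc2)c1
F3 | step 10 | 3-[3,5-bis(benzyloxy)-4-methoxyphenyl]-N-methoxy-N-methylprop-2-ynamide | CON(C)C(=O)C#Cc1cc(OCc2ccccc2)c(OC)c(OCc2ccccc2)c1
F4 | step 10 | [3,4,6-trimethoxy-2-(methoxymethoxy)phenyl]lithium | COCOc1c([Li])c(OC)cc(OC)c1OC
F5 | step 10 | 3-[3,5-bis(benzyloxy)-4-methoxyphenyl]-1-[3,4,6-trimethoxy-2-(methoxymethoxy)phenyl]prop-2-yn-1-one | COCOc1c(C(=O)C#Cc2cc(OCc3ccccc3)c(OC)c(OCc3ccccc3)c2)c(OC)cc(OC)c1OC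
F6 | step 11 | racemic cis-fused 2-[3,5-bis(benzyloxy)-4-methoxyphenyl]-2,3-epoxy-5,7,8-trimethoxy-2,3-dihydro-4H-chromen-4-one (one enantiomer drawn) | COc1cc(OC)c2C(=O)[C@H]5O[C@@]5(c3cc(OCc4ccccc4)c(OC)c(OCc4ccccc4)c3)Oc2c1OC
F7 | step 12 | 2-(3,5-dihydroxy-4-methoxyphenyl)-3-hydroxy-5,7,8-trimethoxy-4H-chromen-4-one | COc1cc(OC)c2c(=O)c(O)c(-c3cc(O)c(OC)c(O)c3)oc2c1OC
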